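**Strategy.** The route rests on cutting both bonds to the C5' carbonyl (side chain numbered from the benzylic carbon C1'; ring A is the arene, ring B the pyranone). This ketone is flanked by the C4' methylene, allylic to the (E)-C2'=C3' alkene, and by C6' of the (Z)-C6'=C7' alkene. A palladium-catalysed carbonylative Stille coupling can therefore assemble the base-sensitive skipped dienone in one neutral operation from three pieces: the western allylic chloride 10, CO, and the eastern (Z)-vinylstannane 29. Stannane 29 already carries ring B and the lactic-acid-derived (R) quaternary centre. Only phenol desilylation follows.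

Key step: step 17

**Western fragment (steps 1–6)**

Step 1
Reactants: 1 methylhydroquinone
Product: 2 4-[(tert-butyldimethylsilyl)oxy]-2-methylphenol
Conditions: TBSCl (1.0 equiv), imidazole, DMF, −20 → 0 °C
Reagents that add atoms: tert-butyldimethylsilyl chloride, CC(C)(C)[Si](C)(C)Cl
Why: The hydroxyl meta to the methyl group is the less hindered one, so imidazole-mediated silyl ether formation with one equivalent of TBSCl should favour it, the minor regioisomer and the bis-ether being removable by chromatography.

Step 2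
Reactants: 2 4-[(tert-butyldimethylsilyl)oxy]-2-methylphenol
Product: 3 2-bromo-4-[(tert-butyldimethylsilyl)oxy]-6-methylphenol
Conditions: NBS, i-Pr2NH (cat.), CH2Cl2, 0 °C
Reagents that add atoms: N-bromosuccinimide, O=C1CCC(=O)N1Br
Why: Amine-catalysed NBS bromination is an electrophilic aromatic substitution delivered ortho to a free phenol, and with the para position blocked by the silyloxy group and one ortho position by the methyl group only C6 remains for it.

Step 3
Reactants: 3 2-bromo-4-[(tert-butyldimethylsilyl)oxy]-6-methylphenol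
Product: 4 (3-bromo-4-methoxy-5-methylphenoxy)(tert-butyl)dimethylsilane
Conditions: MeI, K2CO3, acetone, rt
Reagents that add atoms: iodomethane, CI
Why: Williamson O-methylation of the phenoxide with MeI under anhydrous carbonate conditions should proceed while the aryl silyl ether, which needs protic base or fluoride for cleavage, stays in place.

Step 4
Reactants: 4 (3-bromo-4-methoxy-5-methylphenoxy)(tert-butyl)dimethylsilane; 5 prenyl bromide
Product: 7 tert-butyl[4-methoxy-3-methyl-5-(3-methylbut-2-en-1-yl)phenoxy]dimethylsilane, via aryllithium 6 (not isolated)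
Conditions: n-BuLi, THF, −78 °C; then 5, CuBr·SMe2 (cat.), −78 → 0 °C
Reagents that add atoms: n-butyllithium, [Li]CCCC (lithium of 6 only)
Why: Bromine–lithium exchange gives an aryllithium stabilised by the ortho methoxy group, and its copper-catalysed allylic substitution at the primary carbon of prenyl bromide (SN2 mode) is the standard way to prenylate an arene.

Step 5
Reactants: 7 tert-butyl[4-methoxy-3-methyl-5-(3-methylbut-2-en-1-yl)phenoxy]dimethylsilane
Product: 8 (2E)-4-{5-[(tert-butyldimethylsilyl)oxy]-2-methoxy-3-methylphenyl}-2-methylbut-2-en-1-ol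
Conditions: SeO2 (cat.), t-BuOOH, salicylic acid (cat.), CH2Cl2, rt
Reagents that add atoms: tert-butyl hydroperoxide, CC(C)(C)OO (oxygen relayed by SeO2, O=[Se]=O)
Why: The SeO2/t-BuOOH allylic oxidation (Riley oxidation, ene reaction then [2,3]-sigmatropic shift) is known to hydroxylate the (E)-methyl group of a prenyl terminus, which fixes the (E) geometry of C2'=C3'.

Step 6
Reactants: 8 (2E)-4-{5-[(tert-butyldimethylsilyl)oxy]-2-methoxy-3-methylphenyl}-2-methylbut-2-en-1-ol
Product: 10 tert-butyl{3-[(2E)-4-chloro-3-methylbut-2-en-1-yl]-4-methoxy-5-methylphenoxy}dimethylsilane, via allylic mesylate 9 (not isolated)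
Conditions: MsCl, 2,4,6-collidine, LiCl, DMF, 0 °C
Reagents that add atoms: methanesulfonyl chloride, CS(=O)(=O)Cl (mesyl group of 9 only); lithium chloride, [Li+].[Cl-]
Why: Mesylation followed by in situ SN2 displacement with chloride at the primary allylic carbon is a standard, non-ionising conversion of allylic alcohols into chlorides without allylic transposition or loss of alkene geometry.

**Eastern fragment (steps 7–16)**

Step 7
Reactants: 11 (S)-lactic acid
Product: 12 (2S,5S)-2-tert-butyl-5-methyl-1,3-dioxolan-4-one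
Conditions: pivalaldehyde, TsOH (cat.), pentane, reflux (Dean–Stark); crystallisation at −78 °C
Reagents that add atoms: pivalaldehyde, CC(C)(C)C=O
Why: Acid-catalysed acetalisation with removal of water closes the dioxolanone without touching the lactic stereocentre, which biases the new acetal centre toward the cis isomer that is then secured by crystallisation.

Step 8
Reactants: 13 (3-bromopropoxy)(tert-butyl)dimethylsilane; 14 propyne
Product: 18 tert-butyl{[(4Z)-5-iodo-4-methylpent-4-en-1-yl]oxy}dimethylsilane, via alkylmagnesium bromide 15 (not isolated), via alkylcopper 16 (not isolated), via alkenylcopper 17 (not isolated)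
Conditions: Mg, Et2O; CuBr·SMe2, Et2O/Me2S, −45 °C; 14, −25 °C; I2, −40 → 0 °C
Reagents that add atoms: magnesium, [Mg] (in 15 only); CuBr·SMe2, Br[Cu].CSC (copper of 16 and 17 only); iodine, II
Why: Syn-carbocupration of propyne places the alkyl group on the internal carbon and copper cis to it on the terminal carbon, and iodinolysis with retention (carbometalation–iodination) then gives the (Z)-trisubstituted vinyl iodide.

Step 9
Reactants: 18 tert-butyl{[(4Z)-5-iodo-4-methylpent-4-en-1-yl]oxy}dimethylsilane
Product: 19 (4Z)-5-iodo-4-methylpent-4-en-1-ol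
Conditions: camphorsulfonic acid (cat.), MeOH, rt
Reagents that add atoms: none
Why: Acid-catalysed methanolysis (transetherification) cleaves the primary alkyl silyl ether and leaves the vinyl iodide alone.

Step 10
Reactants: 19 (4Z)-5-iodo-4-methylpent-4-en-1-ol
Product: 20 (1Z)-1,5-diiodo-2-methylpent-1-ene
Conditions: I2, PPh3, imidazole, CH2Cl2, 0 °C → rt
Reagents that add atoms: iodine, II
Why: Appel-type iodination converts the primary alcohol into the iodide by SN2 displacement of an alkoxyphosphonium ion, the vinyl iodide being inert.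

Step 11
Reactants: 12 (2S,5S)-2-tert-butyl-5-methyl-1,3-dioxolan-4-one; 20 (1Z)-1,5-diiodo-2-methylpent-1-ene
Product: 22 (2S,5R)-2-tert-butyl-5-[(4Z)-5-iodo-4-methylpent-4-en-1-yl]-5-methyl-1,3-dioxolan-4-one, via lithium enolate 21 (not isolated)
Conditions: LDA, THF, −78 °C; then 20, DMPU, −78 → −30 °C
Reagents that add atoms: lithium diisopropylamide, [Li]N(C(C)C)C(C)C (lithium of 21 only)
Why: Deprotonation leaves the tert-butyl acetal centre as the only stereo-element, and SN2 enolate alkylation by the primary iodide on the face anti to tert-butyl (self-regeneration of stereocentres) puts the chain where hydrogen was, which sets the (R) quaternary carbinol carbon while the vinyl iodide stays inert.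

Step 12
Reactants: 22 (2S,5R)-2-tert-butyl-5-[(4Z)-5-iodo-4-methylpent-4-en-1-yl]-5-methyl-1,3-dioxolan-4-one
Product: 23 (2R,6Z)-2-hydroxy-7-iodo-N-methoxy-N,2,6-trimethylhept-6-enamide
Conditions: MeNH(OMe)·HCl, i-PrMgCl, THF, −20 → 0 °C
Reagents that add atoms: N,O-dimethylhydroxylamine hydrochloride, CNOC.Cl
Why: Aminolysis of the lactone carbonyl by the magnesium amide (Weinreb amide formation) opens the acylal, which then sheds pivalaldehyde, and the quaternary stereocentre has no acidic hydrogen to lose.

Step 13
Reactants: 23 (2R,6Z)-2-hydroxy-7-iodo-N-methoxy-N,2,6-trimethylhept-6-enamide; 24 4-bromo-2-methylbut-1-ene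
Product: 26 (6R,10Z)-6-hydroxy-11-iodo-2,6,10-trimethylundeca-1,10-dien-5-one, via 3-methylbut-3-enylmagnesium bromide 25 (not isolated)
Conditions: 24, Mg, THF; then 23, THF, −10 → 0 °C; aq. NH4Cl
Reagents that add atoms: magnesium, [Mg] (in 25 only)
Why: In this Weinreb ketone synthesis one equivalent of the Grignard reagent deprotonates the tertiary hydroxyl and a second adds once to give a chelated tetrahedral intermediate that releases the ketone only on work-up, a primary alkyl Grignard reagent not exchanging with the vinyl iodide at this temperature.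

Step 14
Reactants: 26 (6R,10Z)-6-hydroxy-11-iodo-2,6,10-trimethylundeca-1,10-dien-5-one
Product: 27 (2R)-2-[(4Z)-5-iodo-4-methylpent-4-en-1-yl]-2,6,6-trimethyloxan-3-one
Conditions: TsOH·H2O (10 mol %), CH2Cl2, rt → 40 °C
Reagents that add atoms: none
Why: In this Brønsted-acid-catalysed Markovnikov hydroalkoxylation, protonation of the 1,1-disubstituted alkene gives a tertiary cation at C6 that the tertiary hydroxyl traps in a 6-exo closure, and because capture by the ketone oxygen is reversible the saturated ring B ketone should be the thermodynamic sink.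

Step 15
Reactants: 27 (2R)-2-[(4Z)-5-iodo-4-methylpent-4-en-1-yl]-2,6,6-trimethyloxan-3-one
Product: 28 (2R)-2-[(4Z)-5-iodo-4-methylpent-4-en-1-yl]-2,6,6-trimethyl-2H-pyran-3(6H)-one
Conditions: IBX, DMSO, 70 °C
Reagents that add atoms: none
Why: IBX-mediated dehydrogenation of a ketone to its enone can act only toward C4 and C5 because C2 is quaternary, so it should introduce the C4=C5 double bond of ring B regiospecifically.

Step 16
Reactants: 28 (2R)-2-[(4Z)-5-iodo-4-methylpent-4-en-1-yl]-2,6,6-trimethyl-2H-pyran-3(6H)-one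
Product: 29 (2R)-2,6,6-trimethyl-2-[(4Z)-4-methyl-5-(tributylstannyl)pent-4-en-1-yl]-2H-pyran-3(6H)-one
Conditions: (Bu3Sn)2, Pd(PPh3)4 (cat.), toluene, 80 °C
Reagents that add atoms: hexabutylditin, CCCC[Sn](CCCC)(CCCC)[Sn](CCCC)(CCCC)CCCC
Why: Palladium-catalysed stannylation of a vinyl iodide with a ditin (oxidative addition, tin–tin transmetalation, reductive elimination) proceeds with retention of alkene geometry under neutral conditions that the enone tolerates.

**Union and completion (steps 17–18)**

Step 17
Reactants: 10 tert-butyl{3-[(2E)-4-chloro-3-methylbut-2-en-1-yl]-4-methoxy-5-methylphenoxy}dimethylsilane; 29 (2R)-2,6,6-trimethyl-2-[(4Z)-4-methyl-5-(tributylstannyl)pent-4-en-1-yl]-2H-pyran-3(6H)-one; 30 carbon monoxide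
Product: 31 (2R)-2-[(4Z,8E)-10-{5-[(tert-butyldimethylsilyl)oxy]-2-methoxy-3-methylphenyl}-4,8-dimethyl-6-oxodeca-4,8-dien-1-yl]-2,6,6-trimethyl-2H-pyran-3(6H)-one
Conditions: Pd2(dba)3 (cat.), PPh3, CO (3 atm), THF, 50 °C
Reagents that add atoms: none
Why: Zerovalent palladium should ionise the C4'–Cl bond of 10 to an η3-allyl complex of divalent palladium, CO then inserts at the unsubstituted C4' terminus to give a β,γ-unsaturated acyl palladium species, the alkenyl group of 29 is transferred from tin with retention, and reductive elimination forms C5'–C6'. The closest known reaction type is the carbonylative Stille coupling of allylic chlorides with vinylstannanes, which delivers allyl vinyl ketones. No ring is closed and no stereocentre is created, the (R) centre of ring B being remote and untouched. The step needs CO uptake to outrun direct allyl–vinyl coupling, which the CO pressure secures, and acyl formation at the primary terminus, which the C2' substituent and the C3' methyl group of the allyl unit secure. The geometry of C2'=C3' should hold because the allyl complex prefers the syn arrangement that corresponds to (E), and that of C6'=C7' because tin-to-palladium alkenyl transfer is stereoretentive. The absence of base keeps the doubly activated C4' methylene from enolising, so neither alkene should drift into conjugation, and the aryl silyl ether keeps the phenol from being acylated by the acyl palladium intermediate.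

Step 18
Reactants: 31 (2R)-2-[(4Z,8E)-10-{5-[(tert-butyldimethylsilyl)oxy]-2-methoxy-3-methylphenyl}-4,8-dimethyl-6-oxodeca-4,8-dien-1-yl]-2,6,6-trimethyl-2H-pyran-3(6H)-one
Product: 32 (2R)-2-[(4Z,8E)-10-(5-hydroxy-2-methoxy-3-methylphenyl)-4,8-dimethyl-6-oxodeca-4,8-dien-1-yl]-2,6,6-trimethyl-2H-pyran-3(6H)-one
Conditions: HF·pyridine, pyridine, THF, 0 °C
Reagents that add atoms: none
Why: Fluoride-mediated desilylation with pyridine-buffered HF·pyridine cleaves the aryl silyl ether under near-neutral conditions, so the C2'=C3' alkene should not move into conjugation and the (Z)-enone should not isomerise.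

**Compound list**

1 | methylhydroquinone (2-methylbenzene-1,4-diol) | Cc1cc(O)ccc1O | starting material
2 | 4-[(tert-butyldimethylsilyl)oxy]-2-methylphenol | Cc1cc(O[Si](C)(C)C(C)(C)C)ccc1O | intermediate
3 | 2-bromo-4-[(tert-butyldimethylsilyl)oxy]-6-methylphenol | Cc1cc(O[Si](C)(C)C(C)(C)C)cc(Br)c1O | intermediate
4 | (3-bromo-4-methoxy-5-methylphenoxy)(tert-butyl)dimethylsilane | COc1c(C)cc(O[Si](C)(C)C(C)(C)C)cc1Br | intermediate
5 | prenyl bromide (1-bromo-3-methylbut-2-ene) | CC(C)=CCBr | starting material
6 | {5-[(tert-butyldimethylsilyl)oxy]-2-methoxy-3-methylphenyl}lithium | COc1c(C)cc(O[Si](C)(C)C(C)(C)C)cc1[Li] | intermediate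
7 | tert-butyl[4-methoxy-3-methyl-5-(3-methylbut-2-en-1-yl)phenoxy]dimethylsilane | COc1c(C)cc(O[Si](C)(C)C(C)(C)C)cc1CC=C(C)C | intermediate
8 | (2E)-4-{5-[(tert-butyldimethylsilyl)oxy]-2-methoxy-3-methylphenyl}-2-methylbut-2-en-1-ol | COc1c(C)cc(O[Si](C)(C)C(C)(C)C)cc1C/C=C(\C)CO | intermediate
9 | (2E)-4-{5-[(tert-butyldimethylsilyl)oxy]-2-methoxy-3-methylphenyl}-2-methylbut-2-en-1-yl methanesulfonate | COc1c(C)cc(O[Si](C)(C)C(C)(C)C)cc1C/C=C(\C)COS(C)(=O)=O | intermediate
10 | tert-butyl{3-[(2E)-4-chloro-3-methylbut-2-en-1-yl]-4-methoxy-5-methylphenoxy}dimethylsilane | COc1c(C)cc(O[Si](C)(C)C(C)(C)C)cc1C/C=C(\C)CCl | intermediate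
11 | (S)-lactic acid | C[C@H](O)C(O)=O | starting material
12 | (2S,5S)-2-tert-butyl-5-methyl-1,3-dioxolan-4-one (cis) | C[C@@H]1O[C@H](C(C)(C)C)OC1=O | intermediate
13 | (3-bromopropoxy)(tert-butyl)dimethylsilane | BrCCCO[Si](C)(C)C(C)(C)C | starting material
14 | propyne | CC#C | starting material
15 | [3-(tert-butyldimethylsilyloxy)propyl]magnesium bromide | Br[Mg]CCCO[Si](C)(C)C(C)(C)C | intermediate
16 | [3-(tert-butyldimethylsilyloxy)propyl]copper (MgBr2 complex) | [Cu]CCCO[Si](C)(C)C(C)(C)C | intermediate
17 | [(1Z)-5-(tert-butyldimethylsilyloxy)-2-methylpent-1-en-1-yl]copper | [Cu]/C=C(/C)CCCO[Si](C)(C)C(C)(C)C | intermediate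
18 | tert-butyl{[(4Z)-5-iodo-4-methylpent-4-en-1-yl]oxy}dimethylsilane | I/C=C(/C)CCCO[Si](C)(C)C(C)(C)C | intermediate
19 | (4Z)-5-iodo-4-methylpent-4-en-1-ol | I/C=C(/C)CCCO | intermediate
20 | (1Z)-1,5-diiodo-2-methylpent-1-ene | I/C=C(/C)CCCI | intermediate
21 | lithium (2S)-2-tert-butyl-5-methyl-1,3-dioxol-4-olate | CC1=C(O[Li])O[C@@H](C(C)(C)C)O1 | intermediate
22 | (2S,5R)-2-tert-butyl-5-[(4Z)-5-iodo-4-methylpent-4-en-1-yl]-5-methyl-1,3-dioxolan-4-one | C[C@]1(CCC/C(C)=C\I)O[C@H](C(C)(C)C)OC1=O | intermediate
23 | (2R,6Z)-2-hydroxy-7-iodo-N-methoxy-N,2,6-trimethylhept-6-enamide | CON(C)C(=O)[C@](C)(O)CCC/C(C)=C\I | intermediate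
24 | 4-bromo-2-methylbut-1-ene | C=C(C)CCBr | starting material
25 | 3-methylbut-3-enylmagnesium bromide | C=C(C)CC[Mg]Br | intermediate
26 | (6R,10Z)-6-hydroxy-11-iodo-2,6,10-trimethylundeca-1,10-dien-5-one | C=C(C)CCC(=O)[C@](C)(O)CCC/C(C)=C\I | intermediate
27 | (2R)-2-[(4Z)-5-iodo-4-methylpent-4-en-1-yl]-2,6,6-trimethyloxan-3-one | C[C@]1(CCC/C(C)=C\I)OC(C)(C)CCC1=O | intermediate
28 | (2R)-2-[(4Z)-5-iodo-4-methylpent-4-en-1-yl]-2,6,6-trimethyl-2H-pyran-3(6H)-one | C[C@]1(CCC/C(C)=C\I)OC(C)(C)C=CC1=O | intermediate
29 | (2R)-2,6,6-trimethyl-2-[(4Z)-4-methyl-5-(tributylstannyl)pent-4-en-1-yl]-2H-pyran-3(6H)-one | CCCC[Sn](CCCC)(CCCC)/C=C(/C)CCC[C@@]1(C)OC(C)(C)C=CC1=O | intermediate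
30 | carbon monoxide | [C-]#[O+] | starting material
31 | (2R)-2-[(4Z,8E)-10-{5-[(tert-butyldimethylsilyl)oxy]-2-methoxy-3-methylphenyl}-4,8-dimethyl-6-oxodeca-4,8-dien-1-yl]-2,6,6-trimethyl-2H-pyran-3(6H)-one | COc1c(C)cc(O[Si](C)(C)C(C)(C)C)cc1C/C=C(\C)CC(=O)/C=C(/C)CCC[C@@]1(C)OC(C)(C)C=CC1=O | intermediate
32 | (2R)-2-[(4Z,8E)-10-(5-hydroxy-2-methoxy-3-methylphenyl)-4,8-dimethyl-6-oxodeca-4,8-dien-1-yl]-2,6,6-trimethyl-2H-pyran-3(6H)-one (CNP0160516.2) | COc1c(C)cc(O)cc1C/C=C(\C)CC(=O)/C=C(/C)CCC[C@@]1(C)OC(C)(C)C=CC1=O | target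

**Step count**

Total: 18 steps. Longest linear sequence: 11 steps (steps 8–18, from 13 and 14 to 32). The western branch is 6 steps and is convergent with it.

**Steps most likely to fail**

Step 17. The allyl palladium intermediate may couple with the stannane before it takes up CO, or it may lose the (E) geometry or let the alkene slide into conjugation while on the metal. The fallback sets out from 10 and 28 and returns at 31; it brings in the ketone carbon as an aldehyde instead of CO and does not need step 16. Alkylation of 2-lithio-1,3-dithiane (1,3-dithiane, n-BuLi, THF, −30 °C) with 10 should give the allyl dithiane F1. S-Methylation and hydrolysis (MeI, CaCO3, aqueous MeCN) should unveil the β,γ-unsaturated aldehyde F2. Nozaki–Hiyama–Kishi addition of vinyl iodide 28 (CrCl2, NiCl2 (cat.), DMSO, rt) is selective for aldehydes over the ring B ketone and keeps the (Z) geometry, and should give the C5' carbinol F3 as an epimer mixture that does not matter. Dess–Martin periodinane (NaHCO3, CH2Cl2, 0 °C) then oxidises F3 to 31.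

Step 16. The stannane, once formed, may couple with unreacted iodide (Stille homocoupling), or tin may be lost by protonolysis during purification. The fallback sets out from 28 and returns at 29. Luche reduction (NaBH4, CeCl3·7H2O, MeOH, −40 °C) masks the ring B ketone as the allylic alcohol F4, an epimer mixture at C3 of ring B. Deprotonation with MeLi, iodine–lithium exchange with t-BuLi (Et2O, −78 °C) and quenching with Bu3SnCl should give the stannyl alcohol F5 with retention of the (Z) geometry. MnO2 (CH2Cl2, rt) then re-oxidises the allylic alcohol to 29.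

Step 14. The tertiary cation may be intercepted by the ketone oxygen or lose a proton faster than the hindered hydroxyl attacks, and the acid may begin to scramble the vinyl iodide geometry. The fallback sets out from 26 and returns at 27. Intramolecular alkoxymercuration (Hg(OCOCF3)2, MeCN, 0 °C; then aqueous NaCl) closes ring B under kinetic control without a free carbocation and should give the chloromercurial F6, an epimer mixture at C6 that is erased in the next operation. Reductive demercuration (NaBH4, aqueous NaOH, THF, −40 °C) replaces mercury by hydrogen to give 27, the hindered ketone being expected to survive the brief cold exposure.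

**Further compounds**

F1 | step 17 | 2-[(2E)-4-{5-[(tert-butyldimethylsilyl)oxy]-2-methoxy-3-methylphenyl}-2-methylbut-2-en-1-yl]-1,3-dithiane | COc1c(C)cc(O[Si](C)(C)C(C)(C)C)cc1C/C=C(\C)CC1SCCCS1
F2 | step 17 | (3E)-5-{5-[(tert-butyldimethylsilyl)oxy]-2-methoxy-3-methylphenyl}-3-methylpent-3-enal | COc1c(C)cc(O[Si](C)(C)C(C)(C)C)cc1C/C=C(\C)CC=O
F3 | step 17 | (2R)-2-[(4Z,8E)-10-{5-[(tert-butyldimethylsilyl)oxy]-2-methoxy-3-methylphenyl}-6-hydroxy-4,8-dimethyldeca-4,8-dien-1-yl]-2,6,6-trimethyl-2H-pyran-3(6H)-one (carbinol epimers) | COc1c(C)cc(O[Si](C)(C)C(C)(C)C)cc1C/C=C(\C)CC(O)/C=C(/C)CCC[C@@]1(C)OC(C)(C)C=CC1=O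
F4 | step 16 | (2R)-2-[(4Z)-5-iodo-4-methylpent-4-en-1-yl]-2,6,6-trimethyl-3,6-dihydro-2H-pyran-3-ol (C3 epimers) | C[C@]1(CCC/C(C)=C\I)OC(C)(C)C=CC1O
F5 | step 16 | (2R)-2,6,6-trimethyl-2-[(4Z)-4-methyl-5-(tributylstannyl)pent-4-en-1-yl]-3,6-dihydro-2H-pyran-3-ol (C3 epimers) | CCCC[Sn](CCCC)(CCCC)/C=C(/C)CCC[C@@]1(C)OC(C)(C)C=CC1O
F6 | step 14 | chloro({(6R)-6-[(4Z)-5-iodo-4-methylpent-4-en-1-yl]-2,6-dimethyl-5-oxooxan-2-yl}methyl)mercury (C2 epimers) | C[C@]1(CCC/C(C)=C\I)OC(C)(C[Hg]Cl)CCC1=O
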